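# Proposed synthesis of (2R,3R,6R,10S)-2,10-dibromochamigr-7(14)-en-3-ol (CNP0114057.1) by enzymatic bromonium spirocyclisation of (E)-γ-bisabolene

Chamigrane numbering is used for all position labels, also in the precursors. Ring B is C1–C5 plus spiro C6, ring A is C6–C11, C14 is the methylidene carbon on C7, C12/C13 are the methyls on C11 and C15 is the methyl on C3. In the systematic names, chamigrane C10, C11 and C7 are locants 8, 7 and 11.

## Analysis of the target

Target 12 is a spiro[5.5]undecane of the chamigrane family. Ring A carries a secondary bromide at C10, a gem-dimethyl carbon C11 and an exocyclic C7=C14 olefin. Ring B carries a secondary bromide at C2 and a tertiary carbinol at C3. There are four stereocentres: the all-carbon spiro centre C6 (R), C10 (S), C2 (R) and C3 (R). In ring A the C10 bromine is cis to C1, so with bromine equatorial C1 is equatorial and C5 axial. In ring B bromine and hydroxyl are trans, bromine lies anti to C7 and the hydroxyl syn to it, so that Br, OH and the bulky C11 can all be equatorial. The sensitive groups are the C2 bromide β to a tertiary alcohol (epoxide closure with base), the acid-labile tertiary alcohol, the neopentyl C10 bromide and a methylidene group that migrates into the ring with acid. The difficulty lies in the vicinal quaternary carbons C6/C11, in relating C6 to C10 with no functional group between them, and in absolute control without a chiral-pool handle. The strategy rests on the triad C10–Br, the C11–C6 bond and the C7=C14 methylidene. This is what remains when a bromonium ion on C10–C11 is opened at C11 by C6 of a C6=C7 olefin and the C7 cation loses a C14 proton.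

## Retrosynthetic reasoning

**12 ⇒ 11.** The C2–Br and C3–O bonds are cut first. A trans bromohydrin on a ring is the anti adduct of a Br+ donor and an oxygen nucleophile to an olefin, so 12 maps onto the C2=C3 olefin of 11. This comes last because the bromohydrin is the most fragile part of 12, and because ring A is then complete and its C7 branch, axial on ring B, can steer the reagent. The forward step must choose the trisubstituted ring olefin over the C7=C14 methylidene, put bromine on C2 on the face away from C7, and bring oxygen to C3 from the opposite face.

**11 ⇒ 8 + 9.** The C6–C11 and C10–Br bonds are cut together. No other disconnection removes ring A, the spiro centre and a stereogenic bromide at once, and it leads to the achiral hydrocarbon 8, which already holds all fifteen carbons. The forward reaction is a bromonium-initiated cation–olefin cyclisation through cation 10, with the bromine taken from 9. It must pick the terminal olefin among three and one of its faces, which is the only source of absolute configuration in the route. It must close through a chair, so that the E geometry of C6=C7 becomes the C6/C10 relationship, and end with loss of a C14 proton.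

**8 ⇒ 7 ⇒ 5.** The tetrasubstituted C6=C7 olefin is the one element of 8 that needs control, since its E and Z forms differ only in which ring methylene faces C8. It is cut back to β-lactone 7, whose thermal decarboxylation is stereospecific, and 7 to β-hydroxy acid 5 by way of 6. Olefin geometry thereby becomes relative configuration at two sp3 centres of a carboxylic acid, where the right diastereomer can be selected before the olefin exists.

**5 ⇒ 2 + 3, 2 ⇒ 1.** The C6–C7 bond of 5 is an aldol bond between the α-carbon of acid 2, as its dianion 4, and the carbonyl of ketone 3. Acid 2 is the hydrolysis product of commercial ester 1. The aldol must tolerate an enolisable ketone and is not expected to tell the two ring arms apart, so a separation is built into it.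

## Alternatives that were turned down

**Alternative 1:** Ring B is cut at C2–C3 and C4–C5, leading back to the spiro cyclobutanone (8S)-8-bromo-9,9-dimethylspiro[3.5]nonane-2,5-dione A2 and 1-(trimethylsilyl)propyne A3.
- **Forward key step:** a zerovalent nickel catalyst with a chiral phosphine joins the cyclobutanone carbonyl carbon to the methyl-bearing alkyne carbon in an oxanickelacycle (C2–C3). β-Carbon elimination opens the four-membered ring and reductive elimination closes C4–C5 to give the 4-silyl spiro enedione A1.
- **For:** in A2 the spiro carbon is not yet a stereocentre, because its two cyclobutanone methylenes are constitutionally the same. The ligand decides which one migrates and so sets C6. This is a better understood way to fix an all-carbon quaternary centre than an enzyme pocket, and on this point the alternative is stronger.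
- **Against:** A1 has the wrong atom at nearly every position that matters (oxygen at C2 and C7, silicon at C4, an sp2 C3). Protodesilylation, enone reduction, C3 hydroxylation, exchange of the C2 oxygen for bromine with the right configuration and methylenation of the hindered C7 ketone all remain, at least six operations with two ketones to distinguish. The C10 bromide must also survive a low-valent nickel catalyst that readily reduces secondary alkyl bromides.
- **Comparison:** the chosen route accepts a less certain key step but needs only one step after it, and its key step installs the C10 bromide instead of having to tolerate it.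

**Alternative 2:** Ring B is cut at C5–C6 and at the C1=C2 double bond of the spiro enone A4, giving (3S)-3-bromo-2,2-dimethyl-6-methylidenecyclohexane-1-carbaldehyde (bromo-γ-cyclocitral) A5 and methyl vinyl ketone A6.
- **Forward key step:** the extended enolate of A5 reacts at its α-carbon C6 with A6 (Michael addition, C5–C6). The methyl ketone then condenses with the aldehyde (aldol condensation, C1=C2), a Robinson-type spiroannulation.
- **For:** cheap reagents and a classical route to a quaternary α-carbon. Ring A of A5 would come from bromonium cyclisation of an acyclic geranyl-type precursor, which is closer to documented reagent chemistry than the cyclisation of 8. On precedent for ring A this plan is stronger.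
- **Against:** the single-enantiomer problem is only moved, since A5 still needs an asymmetric bromonium cyclisation. C6 would be set on a planar enolate whose faces are both flanked by a C11 methyl and differ only through the C10 bromine two bonds away. The dienolate can also react at C14, and base moves the exocyclic olefin of A5 into conjugation and endangers the bromide. A4 still lacks the C3 methyl and has unsaturation at C1=C2 where the target has C2–Br. Reduction, bromination at C2 in competition with the nearly equivalent C4, and a face-selective methyl addition to an α-bromo ketone would follow.
- **Comparison:** the chosen route sets C6 and C10 in one chair-controlled event and reaches the bromohydrin by a single addition to an olefin that is already in place.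

**Alternative 3:** Only the C2–C3 bond of ring B is cut, giving the keto aldehyde 2-[(1R,3S)-3-bromo-2,2-dimethyl-6-methylidene-1-(3-oxobutyl)cyclohexyl]acetaldehyde A8.
- **Forward key step:** a chiral triazolium-derived carbene turns the C2 aldehyde into its acyl anion equivalent (Breslow intermediate), which adds to the C3 methyl ketone and closes ring B as the α-ketol A7.
- **For:** mild, neutral conditions that tolerate bromide and olefin, and clean aldehyde-over-ketone chemoselectivity. The C3 carbinol is made at the right oxidation level with its configuration set by a catalyst and not by substrate bias. In this respect it is stronger than the bromohydrin step of the chosen route.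
- **Against:** the hard part is already inside A8: a quaternary C6 next to C11, carrying two arms that differ by one methylene, in a fixed relation to C10. The benzoin step does nothing to build it. Afterwards the C2 ketone of A7 must become a bromide by reduction and displacement with inversion at a carbon flanked by a tertiary carbinol, where elimination and epoxide or pinacol-type paths compete.
- **Comparison:** it is several steps longer on both sides of its key step. The chosen route solves C6, C10 and ring A together and leaves one addition for C2 and C3.

Key step: step 5

## Route

Remark: compounds 1, 2 and 5–7 are racemates (each SMILES shows one enantiomer). Their stereocentres disappear in step 4, and absolute configuration first arises in step 5.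

Step 1
Reactants: 1 methyl 4-methylcyclohex-3-ene-1-carboxylate
Product: 2 4-methylcyclohex-3-ene-1-carboxylic acid
Conditions: LiOH·H2O, THF/MeOH/H2O, 25 °C; then aq. HCl
Reagents that add atoms: lithium hydroxide, [Li+].[OH-]
Why: Ester saponification; the α-stereocentre of 1 is of no consequence because it is erased on enolisation in step 2, and the ring olefin is inert to hydroxide.

Step 2
Reactants: 2 4-methylcyclohex-3-ene-1-carboxylic acid; 3 6-methylhept-5-en-2-one
Product: 5 rac-(1R)-1-[(2R)-2-hydroxy-6-methylhept-5-en-2-yl]-4-methylcyclohex-3-ene-1-carboxylic acid, via dilithium enediolate 4 (not isolated)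
Conditions: LiN(i-Pr)2 (2.2 equiv), THF, 0 → 40 °C; 3, −78 → 0 °C; aq. HCl; fractional crystallisation
Reagents that add atoms: none
Why: Aldol addition of a carboxylic acid dianion to a ketone forms the C6–C7 bond; the two racemic diastereomers differ in whether ring methylene C1 or C5 lies on the side of the C14 methyl, and the one with C1 and C14 syn is isolated by crystallisation of the acids, with chromatography in reserve. Little facial preference is expected, so the step is planned as a separation and not as a selective reaction.

Step 3
Reactants: 5 rac-(1R)-1-[(2R)-2-hydroxy-6-methylhept-5-en-2-yl]-4-methylcyclohex-3-ene-1-carboxylic acid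
Product: 7 rac-(3R,4R)-3,7-dimethyl-3-(4-methylpent-3-en-1-yl)-2-oxaspiro[3.5]non-6-en-1-one, via mixed benzenesulfonic anhydride 6 (not isolated)
Conditions: PhSO2Cl (2 equiv), pyridine, 0 °C
Reagents that add atoms: none
Why: β-Lactonisation of a β-hydroxy acid by carboxyl activation: the carboxylate is sulfonylated to 6 and the tertiary hydroxyl attacks the acyl carbon, so no bond to C6 or C7 is broken and both centres are retained.

Step 4
Reactants: 7 rac-(3R,4R)-3,7-dimethyl-3-(4-methylpent-3-en-1-yl)-2-oxaspiro[3.5]non-6-en-1-one
Product: 8 (E)-γ-bisabolene [(4E)-1-methyl-4-(6-methylhept-5-en-2-ylidene)cyclohex-1-ene]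
Conditions: neat, 140 °C, N2, base-washed glassware; bulb-to-bulb distillation
Reagents that add atoms: none
Why: Thermal [2+2] cycloreversion of a β-lactone loses CO2 suprafacially, so the groups that are cis on the four-membered ring (C14 methyl and C1) stay cis on the C6=C7 olefin, which is the E isomer; the neutral, acid-free melt should spare the skipped triene from olefin migration.

Step 5
Reactants: 8 (E)-γ-bisabolene; 9 potassium bromide
Product: 11 (6R,8S)-8-bromo-3,7,7-trimethyl-11-methylidenespiro[5.5]undec-2-ene [(6R,10S)-10-bromo-β-chamigrene], via tertiary C7 cation 10 (not isolated)
Conditions: vanadium bromoperoxidase (panel hit that gives the 6R,10S enantiomer), Na3VO4 (0.1 mM), H2O2 (1.1 equiv, slow addition), MES buffer pH 6.5/EtOH 3:2, 23 °C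
Reagents that add atoms: none
Why: Proposed new method: the vanadate site of the enzyme oxidises bromide with H2O2 to a bound hypobromite-level Br+ donor that transfers Br+ to the si face of C10 of the terminal C10=C11 olefin of 8, the bromonium carbon C11 is attacked by C6 of the tetrasubstituted olefin to give cation 10, and 10 loses a C14 proton; the closest known reaction types are the vanadium bromoperoxidase bromonium cyclisation of acyclic terpene alcohols such as nerolidol and the reagent-based bromonium polyene cyclisation with Et2SBr·SbCl5Br, neither shown with an alkylidenecyclohexene terminator that forms a spiro centre. Ring A closes in the 6-endo mode (endo with respect to both the C10–C11 bromonium and the C6=C7 olefin) through a chair. C10 (S) is set by the enzyme's choice of olefin face, the only element of absolute control. C6 (R) follows from C10 by anti addition in the chair, which places bromine equatorial, and from the E geometry, which holds C1 trans to C8 so that C1 becomes equatorial on ring A and cis to bromine. The step needs site selectivity among three olefins, which is helped by the terminal trisubstituted olefin being the least hindered and the first to enter a hydrophobic channel. It also needs proton loss from C14 and not from C8, which is favoured statistically and sterically (three rotating methyl hydrogens against one axial C8 hydrogen beside the spiro centre) but is not secured. Capture of cation 10 by the aqueous medium is the main competing path.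

Step 6
Reactants: 11 (6R,8S)-8-bromo-3,7,7-trimethyl-11-methylidenespiro[5.5]undec-2-ene
Product: 12 (2R,3R,6R,8S)-2,8-dibromo-3,7,7-trimethyl-11-methylidenespiro[5.5]undecan-3-ol [(2R,3R,6R,10S)-2,10-dibromochamigr-7(14)-en-3-ol]
Conditions: NBS (1.05 equiv), acetone/H2O 4:1, 0 °C, dark
Reagents that add atoms: N-bromosuccinimide, O=C1CCC(=O)N1Br; water, O
Why: Bromohydrin formation (anti addition of Br+ and water): the trisubstituted C2=C3 olefin is more nucleophilic and less encumbered than the C7=C14 methylidene beside the spiro centre. Br+ should enter at C2 anti to C7, which is axial on ring B and holds its C14 methylene over the other face of the C1–C2 edge, and water opens at tertiary C3 anti to bromine (Markovnikov), setting C2 (R) and C3 (R) as the trans bromohydrin with Br, OH and C11 all equatorial.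

## Compound list

1 | methyl 4-methylcyclohex-3-ene-1-carboxylate (racemic) | COC(=O)C1CCC(C)=CC1 | starting material
2 | 4-methylcyclohex-3-ene-1-carboxylic acid (racemic) | OC(=O)C1CCC(C)=CC1 | intermediate
3 | 6-methylhept-5-en-2-one | CC(=O)CCC=C(C)C | starting material
4 | dilithium enediolate of 2, dilithium (4-methylcyclohex-3-en-1-ylidene)methanediolate | [Li+].[Li+].[O-]C([O-])=C1CCC(C)=CC1 | intermediate
5 | rac-(1R)-1-[(2R)-2-hydroxy-6-methylhept-5-en-2-yl]-4-methylcyclohex-3-ene-1-carboxylic acid | O[C@](C)(CCC=C(C)C)[C@]1(C(=O)O)CC=C(C)CC1 | intermediate
6 | mixed anhydride of 5 with benzenesulfonic acid (same configuration as 5) | O[C@](C)(CCC=C(C)C)[C@]1(C(=O)OS(=O)(=O)c2ccccc2)CC=C(C)CC1 | intermediate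
7 | rac-(3R,4R)-3,7-dimethyl-3-(4-methylpent-3-en-1-yl)-2-oxaspiro[3.5]non-6-en-1-one (C14 methyl and C1 on the same face of the lactone ring) | O=C1O[C@](C)(CCC=C(C)C)[C@@]12CC=C(C)CC2 | intermediate
8 | (E)-γ-bisabolene, (4E)-1-methyl-4-(6-methylhept-5-en-2-ylidene)cyclohex-1-ene | CC(C)=CCC/C(C)=C1/CC=C(C)CC1 | intermediate
9 | potassium bromide | [K+].[Br-] | starting material
10 | (6R,10S)-10-bromochamigr-2-en-7-yl cation (tertiary cation at C7) | C[C+]1CC[C@H](Br)C(C)(C)[C@@]12CCC(C)=CC2 | intermediate
11 | (6R,8S)-8-bromo-3,7,7-trimethyl-11-methylidenespiro[5.5]undec-2-ene, (6R,10S)-10-bromo-β-chamigrene | C=C1CC[C@H](Br)C(C)(C)[C@@]12CCC(C)=CC2 | intermediate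
12 | (2R,3R,6R,8S)-2,8-dibromo-3,7,7-trimethyl-11-methylidenespiro[5.5]undecan-3-ol | C=C1CC[C@H](Br)C(C)(C)[C@@]12CC[C@@](C)(O)[C@H](Br)C2 | target

## Step count and least certain steps

Total: 6 steps. Longest linear sequence: 6 steps (1 → 2 → 5 → 7 → 8 → 11 → 12).

**Step 5 (key step, proposed new method).**
- **Most likely failure:** the oxidised bromine leaves the active site as free hypobromite and reacts in bulk solution. Control of the olefin face is then lost (racemic product), and so is control of the site (bromohydrin formation at C2=C3 or C6=C7). Cation 10 may also be captured by the aqueous medium, or lose its proton from C8 to give the endocyclic olefin.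
- **Fallback (known chemistry, sets out from 8 and rejoins the route at 12):** the reagent-based bromonium polyene cyclisation with Et2SBr·SbCl5Br in MeNO2 at −25 °C is water-free and should follow the same chair rule. It gives the racemate, that is 11 together with its mirror image (6S,8R)-8-bromo-3,7,7-trimethyl-11-methylidenespiro[5.5]undec-2-ene F1. Step 6 is run on the racemate. The product, 12 with its enantiomer (2S,3S,6S,8R)-2,8-dibromo-3,7,7-trimethyl-11-methylidenespiro[5.5]undecan-3-ol F2, is resolved by preparative chromatography on a cellulose tris(3,5-dimethylphenylcarbamate) phase, where the tertiary hydroxyl gives the phase a handle. Enzyme control is thus replaced by diastereocontrol plus resolution, at the cost of half the material.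

**Step 2.**
- **Most likely failure:** no useful preference between the two diastereomeric adducts, which differ only in the remote position of the ring double bond, and a separation that does not succeed by crystallisation. Proton transfer from ketone 3 to dianion 4 and retro-aldol cleavage on warming would lower conversion further.
- **Fallback (sets out from 3 and rejoins at 8):** the olefin geometry is fixed by a stereospecific syn carbocupration instead of a separation.
  - Ketone 3 is converted through its kinetic enol phosphate (LiN(i-Pr)2, ClP(O)(OEt)2, then LiN(i-Pr)2, 2.2 equiv) into 6-methylhept-5-en-1-yne F3, which is carboxylated (n-BuLi, ClCO2Me) to methyl 7-methyloct-6-en-2-ynoate F4.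
  - Me2CuLi adds syn across the triple bond at −78 °C and the α-cuprio ester is trapped with allyl bromide to give methyl (2Z)-3,7-dimethyl-2-(prop-2-en-1-yl)octa-2,6-dienoate F5. The new methyl and the allyl group are cis by mechanism.
  - i-Bu2AlH gives (2Z)-3,7-dimethyl-2-(prop-2-en-1-yl)octa-2,6-dien-1-ol F6, and CBr4/PPh3 gives (2Z)-1-bromo-3,7-dimethyl-2-(prop-2-en-1-yl)octa-2,6-diene F7.
  - 2-Methylallylmagnesium chloride in THF displaces the bromide at the primary carbon to give (5E)-2,6,10-trimethyl-5-(prop-2-en-1-yl)undeca-1,5,9-triene F8.
  - Ring-closing metathesis with the second-generation Grubbs catalyst joins the allyl and methallyl termini into ring B and gives 8, with the allyl-derived C1 cis to the C14 methyl.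

**Step 6.**
- **Most likely failure:** poor facial selectivity. The chair-like diaxial opening that is normally preferred would need bromine on the C7 face of ring B, so steric approach control and the stereoelectronic preference pull in opposite directions. Attack on the C7=C14 methylidene and allylic bromination are lesser risks.
- **Fallback (sets out from 11 and returns to 11):** selection is replaced by sorting and recycling. The trans bromohydrin of the wrong face, (2S,3S,6R,8S)-2,8-dibromo-3,7,7-trimethyl-11-methylidenespiro[5.5]undecan-3-ol F9, is separated from 12 by chromatography. It is returned to 11 by reductive elimination with Zn dust in AcOH, which should leave the unactivated C10 bromide alone, and 11 is resubmitted to step 6.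

## Further compounds

F1 | step 5 | (6S,8R)-8-bromo-3,7,7-trimethyl-11-methylidenespiro[5.5]undec-2-ene (enantiomer of 11) | C=C1CC[C@@H](Br)C(C)(C)[C@]12CCC(C)=CC2
F2 | step 5 | (2S,3S,6S,8R)-2,8-dibromo-3,7,7-trimethyl-11-methylidenespiro[5.5]undecan-3-ol (enantiomer of 12) | C=C1CC[C@@H](Br)C(C)(C)[C@]12CC[C@](C)(O)[C@@H](Br)C2
F3 | step 2 | 6-methylhept-5-en-1-yne | C#CCCC=C(C)C
F4 | step 2 | methyl 7-methyloct-6-en-2-ynoate | COC(=O)C#CCCC=C(C)C
F5 | step 2 | methyl (2Z)-3,7-dimethyl-2-(prop-2-en-1-yl)octa-2,6-dienoate | C=CC/C(C(=O)OC)=C(\C)CCC=C(C)C
F6 | step 2 | (2Z)-3,7-dimethyl-2-(prop-2-en-1-yl)octa-2,6-dien-1-ol | C=CC/C(CO)=C(\C)CCC=C(C)C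
F7 | step 2 | (2Z)-1-bromo-3,7-dimethyl-2-(prop-2-en-1-yl)octa-2,6-diene | C=CC/C(CBr)=C(\C)CCC=C(C)C
F8 | step 2 | (5E)-2,6,10-trimethyl-5-(prop-2-en-1-yl)undeca-1,5,9-triene | C=CC/C(CCC(C)=C)=C(\C)CCC=C(C)C
F9 | step 6 | (2S,3S,6R,8S)-2,8-dibromo-3,7,7-trimethyl-11-methylidenespiro[5.5]undecan-3-ol | C=C1CC[C@H](Br)C(C)(C)[C@@]12CC[C@](C)(O)[C@@H](Br)C2
A1 | alternative 1 | (6R,10S)-10-bromo-3,11,11-trimethyl-4-(trimethylsilyl)spiro[5.5]undec-3-ene-2,7-dione (chamigrane numbering) | O=C1CC[C@H](Br)C(C)(C)[C@@]12CC([Si](C)(C)C)=C(C)C(=O)C2
A2 | alternative 1 | (8S)-8-bromo-9,9-dimethylspiro[3.5]nonane-2,5-dione | O=C1CC[C@H](Br)C(C)(C)C12CC(=O)C2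
A3 | alternative 1 | 1-(trimethylsilyl)propyne | CC#C[Si](C)(C)C
A4 | alternative 2 | (6R,10S)-10-bromo-11,11-dimethyl-7-methylidenespiro[5.5]undec-1-en-3-one (chamigrane numbering) | C=C1CC[C@H](Br)C(C)(C)[C@@]12CCC(=O)C=C2
A5 | alternative 2 | (3S)-3-bromo-2,2-dimethyl-6-methylidenecyclohexane-1-carbaldehyde | C=C1CC[C@H](Br)C(C)(C)C1C=O
A6 | alternative 2 | methyl vinyl ketone (but-3-en-2-one) | CC(=O)C=C
A7 | alternative 3 | (3R,6R,10S)-10-bromo-3-hydroxy-3,11,11-trimethyl-7-methylidenespiro[5.5]undecan-2-one (chamigrane numbering) | C=C1CC[C@H](Br)C(C)(C)[C@@]12CC[C@@](C)(O)C(=O)C2
A8 | alternative 3 | 2-[(1R,3S)-3-bromo-2,2-dimethyl-6-methylidene-1-(3-oxobutyl)cyclohexyl]acetaldehyde | C=C1CC[C@H](Br)C(C)(C)[C@@]1(CC=O)CCC(C)=O
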